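Larch reached 9.1% by 12.0 d, more than any birch reading, although birch ran to 50.0 d and its flask was 22.0 K cooler.

common to all: substrate 0.50 M
- birch: partner 0.75 equiv; temperature 60 °C; run made earlier
- larch: partner 1.1 equiv; temperature 82 °C; run made earlier
- alpha: partner 1.50 equiv; at 90 °C until 5.0 d, from then on at 50 °C; time 15 d
- eta: partner 1.50 equiv; temperature 90 °C; time 15 d
- beta: partner 1.50 equiv; temperature 70 °C; time 15 d
- delta: partner 1.50 equiv; temperature 50 °C; time 15 d

| run | time / d | product / % |
|---|---|---|
| birch | 10.0 | 0.4 |
| birch | 20.0 | 0.2 |
| birch | 25.0 | 0 |
| birch | 40.0 | 0 |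
| birch | 50.0 | 0.3 |
| larch | 1.04 | 0 |
| larch | 1.67 | 0.1 |
| larch | 2.50 | 0.5 |
| larch | 4.00 | 1.1 |
| larch | 8.00 | 5.1 |
| larch | 12.0 | 9.1 |

(scatter of a reading: 0.5 percentage points)

- steps under discussion: partner + intermediate B -> intermediate C; partner <-> dormant form; substrate -> intermediate B; intermediate C <-> intermediate D; substrate + partner <-> intermediate A; intermediate C -> decomposed reagent; intermediate C -> product

* the best flask by amount of product, in percent of the substrate charged; "all alike" if 1.5 percentage points covers them all (alpha / eta / beta / delta / all alike)
* amount of product at the end, in percent of the substrate charged, alpha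
* amount of product at the end, in percent of the substrate charged, eta
* amount of product at the end, in percent of the substrate charged, beta
* amount of product at the end, in percent of the substrate charged, delta

The last two larch readings give a late slope of 0.0100 /d of the charge. That line meets zero at the lag, the induction period in which the intermediates fill, 2.90 d. Before twice the lag, a parabola joins the line smoothly: product is the slope times the square of the time, divided by 4 lags. For larch at 2.50 d it gives 0.539% against a reading of 0.5%. Control passes from lag to slope at that crossing.

The reckoning sets the partner charges aside and lets one temperature factor raise the slope and shorten the lag. Birch, read as a straight line under twice the scatter, makes that factor 50.0, and eta comes to 59.3%.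

That link is weak, since birch lies inside its own lag. On the parabola the factor is 14.7, and birch's run is shorter than its doubled lag. The steepness is 0.122 /K. At eta's temperature the factor is 2.66, so the lag is 1.09 d and eta reaches 36.9%.

Alpha's hot window gives 10.4%, and alpha's lag is over before the change. Alpha's cold stretch therefore runs on the line at the slope for 50 °C and adds 0.201%. Beta's run is shorter than its doubled lag, so beta stays on the parabola at 1.03%. Delta does too, at 0.00783%.

The forecast, also reading “a lag of about 3 d”, named eta with 17%, 45%, 5% and 0.3% for alpha, eta, beta and delta, higher than this reckoning for eta.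

The flasks end at 11.0% in alpha, 34.7% in eta, 1.58% in beta and 0.0142% in delta, so eta leads.

    partner + intermediate B → intermediate C (k = 0.0870 /M/h, Ea = 79.0 kJ/mol)
    partner ⇌ dormant form (K = 0.300, k = 0.0150 /h, Ea = 120 kJ/mol, ΔH = −8.00 kJ/mol)
    substrate → intermediate B (k = 0.00580 /h, Ea = 128 kJ/mol)
    intermediate C ⇌ intermediate D (K = 11.0, k = 0.0700 /h, Ea = 109 kJ/mol, ΔH = −41.0 kJ/mol)
    substrate + partner ⇌ intermediate A (K = 1.40 /M, k = 0.0650 /M/h, Ea = 93.0 kJ/mol, ΔH = −90.0 kJ/mol)
    intermediate C → decomposed reagent (k = 0.0200 /h, Ea = 115 kJ/mol)
    intermediate C → product (k = 0.0490 /h, Ea = 117 kJ/mol)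
    (constants at 90 °C)

Alpha held 10.7% of product at 5.00 d and 11.0% at 15.0 d, against 10.4% from its hot window after the lag of 1.09 d. The neighbouring flask is alpha with 2.50 equiv of partner. The reckoning contains no partner, so slope and lag are unchanged and the neighbour's hot window again gives 10.4%. The neighbour ends with 10.2% of product.

The numbers in the tables were generated by integration for substances that don't exist; noise was put on by code.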